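**Retrosynthetic overview**

1. The target chlorovulone, methyl (5Z,7Z,12R,14Z)-10-chloro-12-hydroxy-9-oxoprosta-5,7,10,14-tetraen-1-oate, comes from its silyl ether 28. The C6–C7 bond is made by Stille coupling of the (Z)-enol triflate 23 (C7 added to C8 as a formyl carbon) with the C1–C6 (Z)-vinylstannane 27, which fixes 7Z and 5Z. C14=C15 comes from a (Z)-Wittig reaction on the C13–C14 aldehyde 15, carried until then as a dimethyl acetal.
2. Feature: in the five-membered ring C8–C9–C10–C11–C12 the chloroenone C9(=O)–C10(Cl)=C11 lies next to the C12 carbinol. Removing C10 with its chlorine leaves a four-membered ring C8–C9–C11–C12, a cyclobutanone with a mirror plane through C9 and C12.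
3. Key disconnection: C9–C10 and C10–C11. Dichlorocarbene from chloroform adds to the C9=C11 silyl enol ether 10 and the adduct opens to chloroenone 14.
4. The C12 configuration comes from enantiotopos-selective enolisation of cyclobutanone 8. Ketone 8 comes from dichloroketene (2+2) cycloaddition to the silyl enol ether of 4,4-dimethoxybutan-2-one, then dechlorination.
5. Ring order: the four-membered ring is formed in step 2 and expanded to the five-membered ring in step 5; no other ring is formed.

Key step: step 5

Assumption: the (R,R)-configured lithium amide is taken to remove the α-proton that leads to 10; if the sense of induction is the opposite, the equally available (S,S)-amine is used with no other change.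

**Route**

Step 1
Reactants: 1 4,4-dimethoxybutan-2-one
Product: 3 tert-butyl[(4,4-dimethoxybut-1-en-2-yl)oxy]dimethylsilane, via lithium enolate 2 (not isolated)
Conditions: LiN(iPr)2, THF, −78 °C; then tBuMe2SiCl, DMPU, −78 °C to rt
Reagents that add atoms: tert-butyldimethylsilyl chloride, CC(C)(C)[Si](C)(C)Cl
Why: Kinetic deprotonation by the hindered amide takes the methyl group and not the methylene next to the acetal, and O-silylation of the enolate gives the 2-silyloxy-1-alkene (kinetic silyl enol ether formation).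

Step 2
Reactants: 3 tert-butyl[(4,4-dimethoxybut-1-en-2-yl)oxy]dimethylsilane; 4 dichloroacetyl chloride
Product: 6 racemic 3-(tert-butyldimethylsilyloxy)-2,2-dichloro-3-(2,2-dimethoxyethyl)cyclobutan-1-one, via dichloroketene 5 (not isolated)
Conditions: Et3N, hexane, rt, slow addition of 4
Reagents that add atoms: none
Why: Ketene–enol ether (2+2) cycloaddition in which the nucleophilic CH2 terminus bonds to the ketene carbonyl carbon, so the silyloxy carbon (future C12) ends up next to CCl2; generating the ketene with amine avoids a Lewis acidic zinc salt that could couple the acetal with the enol ether.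

Step 3
Reactants: 6 racemic 3-(tert-butyldimethylsilyloxy)-2,2-dichloro-3-(2,2-dimethoxyethyl)cyclobutan-1-one
Product: 8 3-(tert-butyldimethylsilyloxy)-3-(2,2-dimethoxyethyl)cyclobutan-1-one, via monochloroketone 7 (not isolated)
Conditions: Zn dust, NH4Cl, MeOH, rt
Reagents that add atoms: none
Why: Stepwise reductive dechlorination of an α,α-dichloroketone by zinc in a buffered protic medium, where the zinc enolate is protonated before it can expel the β-silyloxy group, as in the usual preparation of 3-alkoxycyclobutanones; the product is achiral.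

Step 4
Reactants: 8 3-(tert-butyldimethylsilyloxy)-3-(2,2-dimethoxyethyl)cyclobutan-1-one
Product: 10 (3R)-3-(tert-butyldimethylsilyloxy)-3-(2,2-dimethoxyethyl)-1-(trimethylsilyloxy)cyclobut-1-ene, via lithium enolate 9 (not isolated)
Conditions: (R,R)-bis(1-phenylethyl)amine, n-BuLi, LiCl, THF, −78 °C; then Me3SiCl and 8, −100 °C (internal quench); non-aqueous work-up
Reagents that add atoms: chlorotrimethylsilane, C[Si](C)(C)Cl
Why: Enantiotopos-selective deprotonation of a prochiral cyclobutanone by a C2-symmetric chiral lithium amide with in situ silyl trapping (chiral lithium amide desymmetrization); the choice between the two α-methylenes makes the silyloxy carbon the C12 stereocentre, and the internal quench should outrun β-elimination and enolate equilibration.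

Step 5
Reactants: 10 (3R)-3-(tert-butyldimethylsilyloxy)-3-(2,2-dimethoxyethyl)-1-(trimethylsilyloxy)cyclobut-1-ene; 11 chloroform
Product: 14 (4S)-4-(tert-butyldimethylsilyloxy)-2-chloro-4-(2,2-dimethoxyethyl)cyclopent-2-en-1-one, via dichlorocarbene 12 (not isolated), via housane adduct 13 (not isolated)
Conditions: CHCl3, KOtBu (added in portions), pentane, −40 to 0 °C; aq. NaHCO3 work-up
Reagents that add atoms: none
Why: Dichlorocarbene, formed by α-elimination from chloroform, adds as an electrophile in a concerted (2+1) manner to the electron-rich C9=C11 enol ether bond and gives the 5,5-dichlorobicyclo[2.1.0]pentane 13, whose central C9–C11 bond is strained and carries the donor oxygen. The chloride syn to the four-membered ring ionises with disrotatory cyclopropyl-to-allyl opening (a two-electron electrocyclic process) that breaks C9–C11, and transfer of the trimethylsilyl group from the resulting 2-chloro-1-silyloxyallyl cation to chloride leaves C9=O and C10(Cl)=C11; any allylic chloride formed by ion-pair return should collapse to the same enone on work-up. The closest known reaction type is the dihalocarbene ring expansion of cyclic silyl enol ethers to 2-halocycloalk-2-enones, together with the ready opening of dihalocarbene adducts of cyclobutenes to 2,3-dihalocyclopentenes. The three-membered ring is closed by cheletropic addition, and the five-membered ring C8–C12 arises by cleavage of the bond shared by the two small rings, not by an end-to-end closure, so that C10 is inserted between C9 and C11. No stereocentre is created in 14: the carbene may attack either face because both bridgehead centres are lost on opening, and C12, which is not touched, keeps the configuration set in step 4. The step needs chemoselective attack on the enol ether and not on the acetal or silyl ether groups, which the nucleophilicity of that bond secures, and a regiochemistry that is fixed by the position of the enol double bond; low temperature in pentane guards against thermal opening of the cyclobutene and base attack on the product.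

Step 6
Reactants: 14 (4S)-4-(tert-butyldimethylsilyloxy)-2-chloro-4-(2,2-dimethoxyethyl)cyclopent-2-en-1-one
Product: 15 2-[(1S)-1-(tert-butyldimethylsilyloxy)-3-chloro-4-oxocyclopent-2-en-1-yl]acetaldehyde
Conditions: Amberlyst-15, acetone/H2O, rt
Reagents that add atoms: water, O
Why: Acid-catalysed acetal hydrolysis; the tertiary silyl ether should survive the resin in wet acetone, and ionisation at C12 is disfavoured because the cation would be conjugated with the enone carbonyl.

Step 7
Reactants: 15 2-[(1S)-1-(tert-butyldimethylsilyloxy)-3-chloro-4-oxocyclopent-2-en-1-yl]acetaldehyde; 16 hexyltriphenylphosphonium bromide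
Product: 18 (4S)-4-(tert-butyldimethylsilyloxy)-2-chloro-4-[(2Z)-oct-2-en-1-yl]cyclopent-2-en-1-one, via hexylidene ylide 17 (not isolated)
Conditions: 16, NaN(SiMe3)2, THF, 0 °C; then ylide added to 15 (slight deficit), THF, −78 to −20 °C
Reagents that add atoms: none
Why: Salt-free Wittig olefination with a non-stabilised ylide gives the (Z)-alkene through the kinetically formed cis-oxaphosphetane, and at −78 °C the aldehyde should react before the ring ketone, as in Wittig side-chain syntheses of jasmonoids that carry a cyclopentenone.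

Step 8
Reactants: 18 (4S)-4-(tert-butyldimethylsilyloxy)-2-chloro-4-[(2Z)-oct-2-en-1-yl]cyclopent-2-en-1-one; 19 2,2,2-trifluoroethyl formate
Product: 21 (4R,5Z)-4-(tert-butyldimethylsilyloxy)-2-chloro-5-(hydroxymethylidene)-4-[(2Z)-oct-2-en-1-yl]cyclopent-2-en-1-one, via lithium dienolate 20 (not isolated)
Conditions: LiN(SiMe3)2, THF, −78 °C; then 19, −78 to 0 °C; aq. NH4Cl
Reagents that add atoms: none
Why: Claisen-type C-formylation of the kinetic enolate at C8, the only enolisable position because C12 is quaternary, with an activated formate; the product should rest as the hydrogen-bonded (Z)-hydroxymethylene ketone, which places the future C7 on C8.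

Step 9
Reactants: 21 (4R,5Z)-4-(tert-butyldimethylsilyloxy)-2-chloro-5-(hydroxymethylidene)-4-[(2Z)-oct-2-en-1-yl]cyclopent-2-en-1-one
Product: 23 (4R,5Z)-4-(tert-butyldimethylsilyloxy)-2-chloro-4-[(2Z)-oct-2-en-1-yl]-5-[(trifluoromethanesulfonyloxy)methylidene]cyclopent-2-en-1-one, via lithium chelate 22 (not isolated)
Conditions: LiN(SiMe3)2, THF, −78 °C; then N-(5-chloropyridin-2-yl)bis(trifluoromethanesulfonyl)imide, −78 to −20 °C; aq. NH4Cl
Reagents that add atoms: N-(5-chloropyridin-2-yl)bis(trifluoromethanesulfonyl)imide, O=S(=O)(N(c1ccc(Cl)cn1)S(=O)(=O)C(F)(F)F)C(F)(F)F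
Why: O-sulfonylation of the lithium-chelated β-ketoaldehyde enolate at the less hindered formyl oxygen keeps the U-shaped geometry, so the triflate group sits syn to C9=O (chelation-controlled enol triflate formation, as used for stereodefined enol triflates of β-ketoesters).

Step 10
Reactants: 24 methyl hex-5-ynoate
Product: 25 methyl 6-(tributylstannyl)hex-5-ynoate
Conditions: Bu3SnOMe, ZnBr2 (cat.), THF, rt
Reagents that add atoms: tributyltin methoxide, CCCC[Sn](CCCC)(CCCC)OC
Why: Stannylation of the terminal alkyne C–H bond by a tin alkoxide with release of methanol (ZnBr2-catalysed), which leaves the methyl ester untouched.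

Step 11
Reactants: 25 methyl 6-(tributylstannyl)hex-5-ynoate
Product: 27 methyl (5Z)-6-(tributylstannyl)hex-5-enoate, via stannyl alkenylzirconocene 26 (not isolated)
Conditions: Cp2Zr(H)Cl, THF, rt, short contact; then H2O
Reagents that add atoms: none
Why: Hydrozirconation adds Zr–H syn across the stannylalkyne with zirconium on the tin-bearing carbon, and protonolysis of the C–Zr bond with retention leaves tin cis to the chain, which is the (Z)-vinylstannane.

Step 12
Reactants: 23 (4R,5Z)-4-(tert-butyldimethylsilyloxy)-2-chloro-4-[(2Z)-oct-2-en-1-yl]-5-[(trifluoromethanesulfonyloxy)methylidene]cyclopent-2-en-1-one; 27 methyl (5Z)-6-(tributylstannyl)hex-5-enoate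
Product: 28 methyl (5Z,7Z,12R,14Z)-12-(tert-butyldimethylsilyloxy)-10-chloro-9-oxoprosta-5,7,10,14-tetraen-1-oate
Conditions: Pd2(dba)3 (cat.), AsPh3, CuI (cat.), NMP, rt, dark
Reagents that add atoms: none
Why: Stille cross-coupling of a vinylogous acyl triflate with an alkenylstannane under neutral conditions goes with retention at both sp2 carbons, forming C6–C7 and carrying over 7Z from the triflate and 5Z from the stannane; oxidative addition into the C–OTf bond should be much faster than into the C10–Cl bond.

Step 13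
Reactants: 28 methyl (5Z,7Z,12R,14Z)-12-(tert-butyldimethylsilyloxy)-10-chloro-9-oxoprosta-5,7,10,14-tetraen-1-oate
Product: 29 methyl (5Z,7Z,12R,14Z)-10-chloro-12-hydroxy-9-oxoprosta-5,7,10,14-tetraen-1-oate
Conditions: aq. HF (48%), MeCN, 0 °C to rt, dark
Reagents that add atoms: none
Why: Cleavage of the tertiary silyl ether by hydrogen fluoride under mildly acidic, non-nucleophilic conditions that the base-sensitive cross-conjugated dienone should tolerate; ionisation at C12 is disfavoured, so the configuration is kept.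

**Compound list**

1 | 4,4-dimethoxybutan-2-one | CC(=O)CC(OC)OC | starting material
2 | lithium 4,4-dimethoxybut-1-en-2-olate | [Li]OC(=C)CC(OC)OC | intermediate
3 | tert-butyl[(4,4-dimethoxybut-1-en-2-yl)oxy]dimethylsilane | C=C(O[Si](C)(C)C(C)(C)C)CC(OC)OC | intermediate
4 | dichloroacetyl chloride | ClC(Cl)C(Cl)=O | starting material
5 | dichloroketene | ClC(Cl)=C=O | intermediate
6 | racemic 3-(tert-butyldimethylsilyloxy)-2,2-dichloro-3-(2,2-dimethoxyethyl)cyclobutan-1-one | COC(OC)CC1(O[Si](C)(C)C(C)(C)C)CC(=O)C1(Cl)Cl | intermediate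
7 | 3-(tert-butyldimethylsilyloxy)-2-chloro-3-(2,2-dimethoxyethyl)cyclobutan-1-one, mixture of stereoisomers | COC(OC)CC1(O[Si](C)(C)C(C)(C)C)CC(=O)C1Cl | intermediate
8 | 3-(tert-butyldimethylsilyloxy)-3-(2,2-dimethoxyethyl)cyclobutan-1-one (achiral) | COC(OC)CC1(O[Si](C)(C)C(C)(C)C)CC(=O)C1 | intermediate
9 | lithium (3R)-3-(tert-butyldimethylsilyloxy)-3-(2,2-dimethoxyethyl)cyclobut-1-en-1-olate | COC(OC)C[C@@]1(O[Si](C)(C)C(C)(C)C)C=C(O[Li])C1 | intermediate
10 | (3R)-3-(tert-butyldimethylsilyloxy)-3-(2,2-dimethoxyethyl)-1-(trimethylsilyloxy)cyclobut-1-ene | COC(OC)C[C@@]1(O[Si](C)(C)C(C)(C)C)C=C(O[Si](C)(C)C)C1 | intermediate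
11 | chloroform | ClC(Cl)Cl | starting material
12 | dichlorocarbene | Cl[C]Cl | intermediate
13 | 5,5-dichloro-3-(tert-butyldimethylsilyloxy)-3-(2,2-dimethoxyethyl)-1-(trimethylsilyloxy)bicyclo[2.1.0]pentane, silyloxy carbon C3 as in 10, both ring-fusion diastereomers | COC(OC)C[C@@]1(O[Si](C)(C)C(C)(C)C)C2C(Cl)(Cl)C2(O[Si](C)(C)C)C1 | intermediate
14 | (4S)-4-(tert-butyldimethylsilyloxy)-2-chloro-4-(2,2-dimethoxyethyl)cyclopent-2-en-1-one | COC(OC)C[C@@]1(O[Si](C)(C)C(C)(C)C)C=C(Cl)C(=O)C1 | intermediate
15 | 2-[(1S)-1-(tert-butyldimethylsilyloxy)-3-chloro-4-oxocyclopent-2-en-1-yl]acetaldehyde | O=CC[C@@]1(O[Si](C)(C)C(C)(C)C)C=C(Cl)C(=O)C1 | intermediate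
16 | hexyltriphenylphosphonium bromide | CCCCCC[P+](c1ccccc1)(c1ccccc1)c1ccccc1.[Br-] | starting material
17 | hexylidenetriphenylphosphorane | CCCCCC=P(c1ccccc1)(c1ccccc1)c1ccccc1 | intermediate
18 | (4S)-4-(tert-butyldimethylsilyloxy)-2-chloro-4-[(2Z)-oct-2-en-1-yl]cyclopent-2-en-1-one | CCCCC/C=C\C[C@@]1(O[Si](C)(C)C(C)(C)C)C=C(Cl)C(=O)C1 | intermediate
19 | 2,2,2-trifluoroethyl formate | O=COCC(F)(F)F | starting material
20 | lithium dienolate of 18 (C8=C9 enolate, C12 unchanged) | CCCCC/C=C\C[C@@]1(O[Si](C)(C)C(C)(C)C)C=C(Cl)C(O[Li])=C1 | intermediate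
21 | (4R,5Z)-4-(tert-butyldimethylsilyloxy)-2-chloro-5-(hydroxymethylidene)-4-[(2Z)-oct-2-en-1-yl]cyclopent-2-en-1-one | CCCCC/C=C\C[C@@]1(O[Si](C)(C)C(C)(C)C)C=C(Cl)C(=O)/C1=C\O | intermediate
22 | lithium salt of 21, chelated (Z)-enolate | CCCCC/C=C\C[C@@]1(O[Si](C)(C)C(C)(C)C)C=C(Cl)C(=O)/C1=C\O[Li] | intermediate
23 | (4R,5Z)-4-(tert-butyldimethylsilyloxy)-2-chloro-4-[(2Z)-oct-2-en-1-yl]-5-[(trifluoromethanesulfonyloxy)methylidene]cyclopent-2-en-1-one | CCCCC/C=C\C[C@@]1(O[Si](C)(C)C(C)(C)C)C=C(Cl)C(=O)/C1=C\OS(=O)(=O)C(F)(F)F | intermediate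
24 | methyl hex-5-ynoate | COC(=O)CCCC#C | starting material
25 | methyl 6-(tributylstannyl)hex-5-ynoate | CCCC[Sn](CCCC)(CCCC)C#CCCCC(=O)OC | intermediate
26 | methyl (5Z)-6-[chlorobis(cyclopentadienyl)zirconio]-6-(tributylstannyl)hex-5-enoate | CCCC[Sn](CCCC)(CCCC)/C(=C\CCCC(=O)OC)[Zr](Cl)(C1C=CC=C1)C1C=CC=C1 | intermediate
27 | methyl (5Z)-6-(tributylstannyl)hex-5-enoate | CCCC[Sn](CCCC)(CCCC)/C=C\CCCC(=O)OC | intermediate
28 | methyl (5Z,7Z,12R,14Z)-12-(tert-butyldimethylsilyloxy)-10-chloro-9-oxoprosta-5,7,10,14-tetraen-1-oate | CCCCC/C=C\C[C@@]1(O[Si](C)(C)C(C)(C)C)C=C(Cl)C(=O)/C1=C\C=C/CCCC(=O)OC | intermediate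
29 | methyl (5Z,7Z,12R,14Z)-10-chloro-12-hydroxy-9-oxoprosta-5,7,10,14-tetraen-1-oate | CCCCC/C=C\C[C@@]1(O)C=C(Cl)C(=O)/C1=C\C=C/CCCC(=O)OC | target

**Step count**

Total: 13 steps. Longest linear sequence: 11 steps (steps 1 to 9, 12 and 13); steps 10 and 11 make the stannane.

**Steps most likely to fail**

Step 5. The siloxycyclobutene may open thermally to a diene, the trimethylsilyl enol ether may be cleaved by the alkoxide before the carbene arrives, or the chloroenone may be consumed by base. The fallback sets out from 10 and inserts C10 without a carbene–base medium. Cyclopropanation with Et2Zn/CH2I2 should give 3-(tert-butyldimethylsilyloxy)-3-(2,2-dimethoxyethyl)-1-(trimethylsilyloxy)bicyclo[2.1.0]pentane F1. Oxidative opening of the siloxycyclopropane with FeCl3 in DMF at 0 °C should give the ring-expanded 3-chloro-4-(tert-butyldimethylsilyloxy)-4-(2,2-dimethoxyethyl)cyclopentan-1-one F2, and NaOAc in MeOH should remove HCl to give (4S)-4-(tert-butyldimethylsilyloxy)-4-(2,2-dimethoxyethyl)cyclopent-2-en-1-one F3. Addition of chlorine across C10=C11 (Et4NCl3, CH2Cl2, 0 °C) should give the 2,3-dichlorocyclopentanone F4, and Et3N should then remove HCl. The route is rejoined at 14.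

Step 4. The two enantiotopic α-methylenes may be poorly distinguished, because the silyloxy and alkyl groups on C3 differ little in size. The fallback sets out from 8 and replaces asymmetric deprotonation by resolution. LiN(iPr)2 and Me3SiCl should give the racemic 3-(tert-butyldimethylsilyloxy)-3-(2,2-dimethoxyethyl)-1-(trimethylsilyloxy)cyclobut-1-ene F5. The conditions of step 5 should convert it into racemic 4-(tert-butyldimethylsilyloxy)-2-chloro-4-(2,2-dimethoxyethyl)cyclopent-2-en-1-one F6. Preparative HPLC on an amylose carbamate chiral stationary phase should separate F6 into 14 and the (4R)-enantiomer F7, which is set aside. The route is rejoined at 14.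

Step 9. The enolate may be sulfonylated without chelate control, which would lose the Z geometry at C7=C8, or at the ring oxygen. The fallback sets out from 18 and builds C7=C8 by aldol addition and elimination; it is not stereocontrolled at C7=C8 and relies on separation.
- Enal: commercial hex-5-ynoic acid F8 is converted with 2 equiv LiN(iPr)2 and paraformaldehyde into 7-hydroxyhept-5-ynoic acid F9. Esterification (MeOH, cat. H2SO4) gives methyl 7-hydroxyhept-5-ynoate F10. Semihydrogenation (H2, Pd/CaCO3 poisoned with Pb(OAc)2, quinoline) gives methyl (5Z)-7-hydroxyhept-5-enoate F11. Oxidation with Dess–Martin periodinane/NaHCO3 gives methyl (5Z)-7-oxohept-5-enoate F12.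
- Coupling: the lithium dienolate 20, made from 18 as in step 8, should add to F12 at −78 °C to give the C7 aldols F13. MsCl/Et3N should give the mesylates F14, and DBU should eliminate them to 28 together with its (7E)-isomer F15, from which 28 is separated by HPLC. The route is rejoined at 28.

**Further compounds**

F1 | step 5 | 3-(tert-butyldimethylsilyloxy)-3-(2,2-dimethoxyethyl)-1-(trimethylsilyloxy)bicyclo[2.1.0]pentane, C3 as in 10 | COC(OC)C[C@@]1(O[Si](C)(C)C(C)(C)C)C2CC2(O[Si](C)(C)C)C1
F2 | step 5 | 3-chloro-4-(tert-butyldimethylsilyloxy)-4-(2,2-dimethoxyethyl)cyclopentan-1-one, C4 as in 14, mixture at C3 | COC(OC)C[C@@]1(O[Si](C)(C)C(C)(C)C)C(Cl)CC(=O)C1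
F3 | step 5 | (4S)-4-(tert-butyldimethylsilyloxy)-4-(2,2-dimethoxyethyl)cyclopent-2-en-1-one | COC(OC)C[C@@]1(O[Si](C)(C)C(C)(C)C)C=CC(=O)C1
F4 | step 5 | 2,3-dichloro-4-(tert-butyldimethylsilyloxy)-4-(2,2-dimethoxyethyl)cyclopentan-1-one, C4 as in 14, mixture at C2 and C3 | COC(OC)C[C@@]1(O[Si](C)(C)C(C)(C)C)C(Cl)C(Cl)C(=O)C1
F5 | step 4 | racemic 3-(tert-butyldimethylsilyloxy)-3-(2,2-dimethoxyethyl)-1-(trimethylsilyloxy)cyclobut-1-ene | COC(OC)CC1(O[Si](C)(C)C(C)(C)C)C=C(O[Si](C)(C)C)C1
F6 | step 4 | racemic 4-(tert-butyldimethylsilyloxy)-2-chloro-4-(2,2-dimethoxyethyl)cyclopent-2-en-1-one | COC(OC)CC1(O[Si](C)(C)C(C)(C)C)C=C(Cl)C(=O)C1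
F7 | step 4 | (4R)-4-(tert-butyldimethylsilyloxy)-2-chloro-4-(2,2-dimethoxyethyl)cyclopent-2-en-1-one | COC(OC)C[C@]1(O[Si](C)(C)C(C)(C)C)C=C(Cl)C(=O)C1
F8 | step 9 | hex-5-ynoic acid | C#CCCCC(=O)O
F9 | step 9 | 7-hydroxyhept-5-ynoic acid | OCC#CCCCC(=O)O
F10 | step 9 | methyl 7-hydroxyhept-5-ynoate | COC(=O)CCCC#CCO
F11 | step 9 | methyl (5Z)-7-hydroxyhept-5-enoate | COC(=O)CCC/C=C\CO
F12 | step 9 | methyl (5Z)-7-oxohept-5-enoate | COC(=O)CCC/C=C\C=O
F13 | step 9 | methyl (5Z,12S,14Z)-12-(tert-butyldimethylsilyloxy)-10-chloro-7-hydroxy-9-oxoprosta-5,10,14-trien-1-oate, mixture at C7 and C8 | CCCCC/C=C\C[C@@]1(O[Si](C)(C)C(C)(C)C)C=C(Cl)C(=O)C1C(O)/C=C\CCCC(=O)OC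
F14 | step 9 | methyl (5Z,12S,14Z)-12-(tert-butyldimethylsilyloxy)-10-chloro-7-(methanesulfonyloxy)-9-oxoprosta-5,10,14-trien-1-oate, mixture at C7 and C8 | CCCCC/C=C\C[C@@]1(O[Si](C)(C)C(C)(C)C)C=C(Cl)C(=O)C1C(OS(C)(=O)=O)/C=C\CCCC(=O)OC
F15 | step 9 | methyl (5Z,7E,12R,14Z)-12-(tert-butyldimethylsilyloxy)-10-chloro-9-oxoprosta-5,7,10,14-tetraen-1-oate | CCCCC/C=C\C[C@@]1(O[Si](C)(C)C(C)(C)C)C=C(Cl)C(=O)/C1=C/C=C\CCCC(=O)OC
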